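The route rests on making the hydroxylated ring (C5–C8) of naphthalene B last. Its C5 oxygen sits next to the C6–C6′ biaryl bond, so C5 is traced to a ketone carbon, C6 to the α-carbon that already bears naphthalene A, and C7/C8 to two vinyl termini. The precursor is therefore a 1-(2-vinylaryl)-2-(naphthalen-6-yl)but-3-en-1-one carrying both bromides. One ruthenium-catalysed ring closure forges C7=C8 and, through enolisation of the naphthalen-1(2H)-one, delivers the dibrominated 6,6′-binaphthol with the hindered biaryl bond already in place. A double Suzuki coupling then installs both (1R,3R)-tetrahydroisoquinolines, and a single hydrogenolysis removes all benzyl groups.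

Key step: step 26

Assumption: the target SMILES fixes only the four stereocentres (all R) and no axial configuration, so the two hindered naphthalene–isoquinoline axes are not controlled (the central 6,6′ axis rotates freely); a mixture of atropisomers would be separated by HPLC if one is wanted.

Numbering: in binaphthyl compounds each naphthalene is numbered as in the target (C2 methyl, C4 methoxy, C5 oxygen); unprimed locants are naphthalene A (isoquinoline at C8), primed locants are naphthalene B (isoquinoline at C1′).

Design note: the C5 oxygen of naphthalene A is carried as a benzyl ether, not an acetal. It tolerates PBr3, indium bromides, the periodinane and the ruthenium carbene, and it leaves with the other benzyl groups in the last step.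

**Naphthalene A fragment (steps 1–11)**

Step 1
Reactants: 1 2-bromo-5-hydroxybenzaldehyde
Product: 2 2-bromo-5-isopropoxybenzaldehyde
Conditions: 2-bromopropane, K2CO3, DMF, 60 °C
Reagents that add atoms: 2-bromopropane, CC(C)Br
Why: Williamson etherification of the phenoxide should proceed cleanly, and the isopropyl ether is chosen because it survives base, hot acetic anhydride and hydride and can later be cleaved by BCl3 without loss of a methyl ether.

Step 2
Reactants: 2 2-bromo-5-isopropoxybenzaldehyde; 3 diethyl succinate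
Product: 4 (E)-4-(2-bromo-5-isopropoxyphenyl)-3-(ethoxycarbonyl)but-3-enoic acid
Conditions: KOtBu, t-BuOH, reflux; then aq. HCl
Reagents that add atoms: none
Why: Stobbe condensation, in which the succinate enolate adds to the aldehyde, the alkoxide lactonises and base-induced opening of the lactone gives the half-ester, expected mainly as the E isomer with the aryl group cis to the CH2CO2H arm as ring closure requires.

Step 3
Reactants: 4 (E)-4-(2-bromo-5-isopropoxyphenyl)-3-(ethoxycarbonyl)but-3-enoic acid
Product: 6 ethyl 4-acetoxy-8-bromo-5-isopropoxynaphthalene-2-carboxylate, via naphthol 5 (not isolated)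
Conditions: Ac2O, NaOAc, 140 °C
Reagents that add atoms: acetic anhydride, CC(=O)OC(C)=O
Why: The mixed anhydride undergoes intramolecular Friedel–Crafts acylation at the only free position ortho to the side chain (it lies ortho to the activating isopropoxy group, the other ortho position carrying bromine), the dienone enolises to naphthol 5 and this is acetylated in situ.

Step 4
Reactants: 6 ethyl 4-acetoxy-8-bromo-5-isopropoxynaphthalene-2-carboxylate
Product: 8 ethyl 8-bromo-5-isopropoxy-4-methoxynaphthalene-2-carboxylate, via potassium naphthoxide 7 (not isolated)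
Conditions: K2CO3, EtOH, rt; evaporate; then MeI, DMF, 40 °C
Reagents that add atoms: iodomethane, CI
Why: Base-mediated ethanolysis removes the aryl acetate far faster than the naphthoate ester (ethanol avoids ester scrambling), and the potassium naphthoxide so formed is O-methylated directly in a Williamson reaction to give the C4 methyl ether.

Step 5
Reactants: 8 ethyl 8-bromo-5-isopropoxy-4-methoxynaphthalene-2-carboxylate
Product: 9 (8-bromo-5-isopropoxy-4-methoxynaphthalen-2-yl)methanol
Conditions: iBu2AlH, CH2Cl2, −78 → 0 °C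
Reagents that add atoms: none
Why: Hydride reduction of the ester to the primary alcohol with iBu2AlH at low temperature should leave the aryl bromide and both ethers untouched.

Step 6
Reactants: 9 (8-bromo-5-isopropoxy-4-methoxynaphthalen-2-yl)methanol
Product: 11 1-bromo-4-isopropoxy-5-methoxy-7-methylnaphthalene, via mesylate 10 (not isolated)
Conditions: MsCl, Et3N, THF, 0 °C; then LiBEt3H, 0 °C → rt
Reagents that add atoms: none
Why: Sulfonylation of the naphthylmethyl alcohol followed by SN2 displacement with the strong hydride donor LiBEt3H deoxygenates the benzylic position to the C2 methyl group, with the aryl bromide inert at 0 °C.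

Step 7
Reactants: 11 1-bromo-4-isopropoxy-5-methoxy-7-methylnaphthalene
Product: 12 4-bromo-8-methoxy-6-methylnaphthalen-1-ol
Conditions: BCl3, CH2Cl2, −78 → −20 °C
Reagents that add atoms: none
Why: Lewis acid cleavage of the secondary alkyl aryl ether by BCl3 (isopropyl lost as 2-chloropropane) is much faster than cleavage of the methyl ether, so the C5 naphthol should be unveiled selectively.

Step 8
Reactants: 12 4-bromo-8-methoxy-6-methylnaphthalen-1-ol
Product: 13 4-bromo-1-hydroxy-8-methoxy-6-methylnaphthalene-2-carbaldehyde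
Conditions: MgCl2, Et3N, (CH2O)n, MeCN, reflux
Reagents that add atoms: paraformaldehyde (as formaldehyde), C=O
Why: Magnesium-mediated ortho-formylation of phenols (Casnati–Skattebøl reaction) delivers formaldehyde within the magnesium naphthoxide chelate to the only free ortho carbon, C6 of naphthalene A (the para carbon C8 carries bromine), and a second formaldehyde oxidises the hydroxymethyl intermediate to the aldehyde.

Step 9
Reactants: 13 4-bromo-1-hydroxy-8-methoxy-6-methylnaphthalene-2-carbaldehyde
Product: 14 1-(benzyloxy)-4-bromo-8-methoxy-6-methylnaphthalene-2-carbaldehyde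
Conditions: BnBr, K2CO3, DMF, 60 °C
Reagents that add atoms: benzyl bromide, BrCc1ccccc1
Why: Williamson benzylation of the hydrogen-bonded naphthol installs a protecting group that withstands all later steps and is removed in the final hydrogenolysis.

Step 10
Reactants: 14 1-(benzyloxy)-4-bromo-8-methoxy-6-methylnaphthalene-2-carbaldehyde
Product: 15 1-[1-(benzyloxy)-4-bromo-8-methoxy-6-methylnaphthalen-2-yl]prop-2-en-1-ol (racemic)
Conditions: CH2=CHMgBr, THF, −78 → 0 °C
Reagents that add atoms: vinylmagnesium bromide, C=C[Mg]Br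
Why: 1,2-Addition of the vinyl Grignard reagent to the aldehyde at low temperature is much faster than halogen–magnesium exchange at the aryl bromide and gives the racemic allylic alcohol.

Step 11
Reactants: 15 1-[1-(benzyloxy)-4-bromo-8-methoxy-6-methylnaphthalen-2-yl]prop-2-en-1-ol
Product: 16 1-(benzyloxy)-4-bromo-2-[(E)-3-bromoprop-1-en-1-yl]-8-methoxy-6-methylnaphthalene
Conditions: PBr3, Et2O, 0 °C; used crude
Reagents that add atoms: phosphorus tribromide, BrP(Br)Br
Why: Bromination with PBr3 proceeds with allylic transposition (ionisation of the electron-rich benzylic phosphite and bromide capture at the terminus) to the conjugated, thermodynamically favoured E cinnamyl-type bromide.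

**Vinyl aldehyde fragment (steps 12–16)**

Step 12
Reactants: 17 3,5-dimethoxytoluene
Product: 19 2,6-dimethoxy-4-methylbenzaldehyde, via aryllithium 18 (not isolated)
Conditions: n-BuLi, TMEDA, Et2O, 0 °C → rt; then DMF, 0 °C; aq. HCl
Reagents that add atoms: N,N-dimethylformamide, CN(C)C=O
Why: Directed ortho-metalation, in which n-BuLi lithiates the position flanked by both methoxy groups and the aryllithium is formylated by DMF.

Step 13
Reactants: 19 2,6-dimethoxy-4-methylbenzaldehyde
Product: 20 3-bromo-2,6-dimethoxy-4-methylbenzaldehyde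
Conditions: NBS (1.0 equiv), MeCN, 0 °C → rt
Reagents that add atoms: N-bromosuccinimide, O=C1CCC(=O)N1Br
Why: Electrophilic aromatic bromination, where the two free ring positions of symmetric 19 are equivalent (each ortho to one methoxy group and para to the other), so one equivalent of NBS can give only this monobromide.

Step 14
Reactants: 20 3-bromo-2,6-dimethoxy-4-methylbenzaldehyde
Product: 21 3-bromo-2-hydroxy-6-methoxy-4-methylbenzaldehyde
Conditions: BCl3 (1.1 equiv), CH2Cl2, −78 → 0 °C
Reagents that add atoms: none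
Why: Chelation-controlled ether cleavage, in which BCl3 bound to the aldehyde oxygen cleaves an ortho methyl ether, and the methoxy group squeezed between formyl and bromine is twisted out of plane (more basic, strain relieved on cleavage), so the hydroxyl is expected next to bromine while the boron chelate protects the second methoxy group.

Step 15
Reactants: 21 3-bromo-2-hydroxy-6-methoxy-4-methylbenzaldehyde
Product: 22 6-bromo-2-formyl-3-methoxy-5-methylphenyl trifluoromethanesulfonate
Conditions: Tf2O, pyridine, CH2Cl2, 0 °C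
Reagents that add atoms: trifluoromethanesulfonic anhydride, O=S(=O)(OS(=O)(=O)C(F)(F)F)C(F)(F)F
Why: O-Sulfonylation of the phenol with triflic anhydride and pyridine gives the aryl triflate that serves as the leaving group for vinylation.

Step 16
Reactants: 22 6-bromo-2-formyl-3-methoxy-5-methylphenyl trifluoromethanesulfonate
Product: 23 3-bromo-6-methoxy-4-methyl-2-vinylbenzaldehyde
Conditions: CH2=CHSnBu3, PdCl2(PPh3)2 (5 mol%), LiCl, DMF, 70 °C
Reagents that add atoms: tributyl(vinyl)stannane, C=C[Sn](CCCC)(CCCC)CCCC
Why: Stille coupling under chloride-rich polar conditions, where oxidative addition of zerovalent palladium to an aryl triflate is preferred over an aryl bromide, here reinforced by the activating ortho formyl group on the triflate and by the electron-rich, doubly flanked position of the bromide.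

**Isoquinoline boronate (steps 17–23)**

Step 17
Reactants: 24 1-(benzyloxy)-3-bromobenzene; 25 tert-butyl (R)-4-methyl-1,2,3-oxathiazolidine-3-carboxylate 2,2-dioxide
Product: 28 tert-butyl (R)-{1-[3-(benzyloxy)phenyl]propan-2-yl}carbamate, via arylmagnesium bromide 26 (not isolated), via N-sulfamate 27 (not isolated)
Conditions: Mg, THF, reflux; then 25, CuI (10 mol%), THF, −20 °C → rt; then 10% aq. citric acid, rt
Reagents that add atoms: none
Why: Copper-catalysed SN2 opening of the cyclic sulfamidate by the aryl Grignard reagent occurs at the primary carbon, so the alaninol-derived stereocentre is untouched and becomes C3 (R), and mild acid then hydrolyses the N-sulfamate without removing the Boc group.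

Step 18
Reactants: 28 tert-butyl (R)-{1-[3-(benzyloxy)phenyl]propan-2-yl}carbamate
Product: 29 tert-butyl (R)-{1-[5-(benzyloxy)-2-bromophenyl]propan-2-yl}carbamate
Conditions: NBS, MeCN, 0 °C → rt
Reagents that add atoms: N-bromosuccinimide, O=C1CCC(=O)N1Br
Why: Electrophilic bromination para to the benzyloxy group (ortho to the alkyl chain), as in 3-alkylanisoles, installs the future C5 bromide, which also blocks this position in the coming ring closure.

Step 19
Reactants: 29 tert-butyl (R)-{1-[5-(benzyloxy)-2-bromophenyl]propan-2-yl}carbamate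
Product: 31 (R)-N-{1-[5-(benzyloxy)-2-bromophenyl]propan-2-yl}acetamide, via primary amine 30 (not isolated)
Conditions: TFA, CH2Cl2, rt; evaporate; then Ac2O, Et3N, CH2Cl2, 0 °C → rt
Reagents that add atoms: acetic anhydride, CC(=O)OC(C)=O
Why: Acidolysis of the Boc group and N-acetylation of the liberated amine provide the amide needed for cyclisation, with no event at the stereocentre.

Step 20
Reactants: 31 (R)-N-{1-[5-(benzyloxy)-2-bromophenyl]propan-2-yl}acetamide
Product: 32 (R)-8-(benzyloxy)-5-bromo-1,3-dimethyl-3,4-dihydroisoquinoline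
Conditions: Tf2O, 2-chloropyridine, CH2Cl2, −78 → 45 °C; aq. NaOH work-up
Reagents that add atoms: none
Why: Bischler–Napieralski cyclisation with amide activation by triflic anhydride, in which the nitrilium ion attacks the only free position ortho to the side chain; this position is ortho to the benzyloxy group, because the other ortho position (para to the benzyloxy group) is blocked by bromine.

Step 21
Reactants: 32 (R)-8-(benzyloxy)-5-bromo-1,3-dimethyl-3,4-dihydroisoquinoline
Product: 33 (1R,3R)-8-(benzyloxy)-5-bromo-1,3-dimethyl-1,2,3,4-tetrahydroisoquinoline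
Conditions: LiAlH4, AlMe3, THF, −78 °C
Reagents that add atoms: none
Why: Hydride reduction of the cyclic imine as its AlMe3 complex, where the bulky N–Al complex reverses the usual facial preference so that hydride enters C1 on the side of the C3 methyl group, a known reagent-controlled route to 1,3-trans (here 1R,3R) tetrahydroisoquinolines (NaBH4 would give cis).

Step 22
Reactants: 33 (1R,3R)-8-(benzyloxy)-5-bromo-1,3-dimethyl-1,2,3,4-tetrahydroisoquinoline
Product: 34 (1R,3R)-2-benzyl-8-(benzyloxy)-5-bromo-1,3-dimethyl-1,2,3,4-tetrahydroisoquinoline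
Conditions: BnBr, K2CO3, MeCN, 60 °C
Reagents that add atoms: benzyl bromide, BrCc1ccccc1
Why: N-Alkylation of the secondary amine with benzyl bromide protects nitrogen for the organometallic steps and is reversed at the end by hydrogenolysis.

Step 23
Reactants: 34 (1R,3R)-2-benzyl-8-(benzyloxy)-5-bromo-1,3-dimethyl-1,2,3,4-tetrahydroisoquinoline
Product: 36 (1R,3R)-2-benzyl-8-(benzyloxy)-1,3-dimethyl-5-(4,4,5,5-tetramethyl-1,3,2-dioxaborolan-2-yl)-1,2,3,4-tetrahydroisoquinoline, via aryllithium 35 (not isolated)
Conditions: n-BuLi, THF, −78 °C; then iPrOBpin, −78 °C → rt; aq. NH4Cl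
Reagents that add atoms: 2-isopropoxy-4,4,5,5-tetramethyl-1,3,2-dioxaborolane, CC(C)OB1OC(C)(C)C(C)(C)O1
Why: Bromine–lithium exchange at −78 °C is faster than benzylic deprotonation and the aryllithium is trapped by the isopropoxy dioxaborolane to give the pinacol boronate.

**Fragment union, key step and end game (steps 24–29)**

Step 24
Reactants: 16 1-(benzyloxy)-4-bromo-2-[(E)-3-bromoprop-1-en-1-yl]-8-methoxy-6-methylnaphthalene; 23 3-bromo-6-methoxy-4-methyl-2-vinylbenzaldehyde
Product: 38 1-(3-bromo-6-methoxy-4-methyl-2-vinylphenyl)-2-[5-(benzyloxy)-8-bromo-4-methoxy-2-methylnaphthalen-6-yl]but-3-en-1-ol (racemic, mainly anti expected), via allylindium dibromide 37 (not isolated)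
Conditions: In powder, DMF, rt; then aq. NH4Cl
Reagents that add atoms: none
Why: Barbier-type indium-mediated allylation, in which the γ-aryl allylindium reagent adds through a six-membered cyclic transition state at its γ carbon, so the carbon bearing naphthalene A bonds to the carbinol carbon (both new centres are erased later), and indium does not insert into aryl bromides.

Step 25
Reactants: 38 1-(3-bromo-6-methoxy-4-methyl-2-vinylphenyl)-2-[5-(benzyloxy)-8-bromo-4-methoxy-2-methylnaphthalen-6-yl]but-3-en-1-ol
Product: 39 1-(3-bromo-6-methoxy-4-methyl-2-vinylphenyl)-2-[5-(benzyloxy)-8-bromo-4-methoxy-2-methylnaphthalen-6-yl]but-3-en-1-one (racemic)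
Conditions: Dess–Martin periodinane, NaHCO3, CH2Cl2, 0 °C; short filtration, used at once
Reagents that add atoms: none
Why: Dess–Martin oxidation under bicarbonate buffer converts the hindered benzylic alcohol into the β,γ-unsaturated ketone under neutral conditions that should not move the alkene into conjugation.

Step 26
Reactants: 39 1-(3-bromo-6-methoxy-4-methyl-2-vinylphenyl)-2-[5-(benzyloxy)-8-bromo-4-methoxy-2-methylnaphthalen-6-yl]but-3-en-1-one
Product: 41 5-(benzyloxy)-1′,8-dibromo-4,4′-dimethoxy-2,2′-dimethyl-6,6′-binaphthalen-5′-ol, via naphthalenone 40 (not isolated)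
Conditions: second-generation Grubbs catalyst RuCl2(=CHPh)(PCy3)(H2IMes) (10 mol%), degassed CH2Cl2 (0.005 M), 40 °C
Reagents that add atoms: none
Why: Ring-closing olefin metathesis by the Chauvin mechanism: the ruthenium benzylidene exchanges onto the more accessible allyl terminus, the new carbene adds across the ortho vinyl group in a [2+2] cycloaddition, and cycloreversion of the ruthenacyclobutane expels ethene and forms C7′=C8′ of naphthalene B. The closest known reaction type is the metathesis of 1-(2-vinylaryl)but-3-en-1-ones to naphthalen-1(2H)-ones that tautomerise to 1-naphthols. The one ring is closed as a six-membered carbocycle between two terminal alkenes of a 1,7-diene, whose reacting ends are held close by the ortho-disubstituted aryl ketone. No stereocentre is created; the racemic C6′ centre becomes sp2 when naphthalenone 40 enolises, and this aromatisation makes the step irreversible. The selectivity needed is ring closure ahead of migration of the β,γ-double bond into conjugation and ahead of intermolecular metathesis; it is secured by using freshly made 39 under neutral, dilute conditions and by the fast six-ring closure, while the aryl bromides, benzyl ether and ketone are inert to the carbene.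

Step 27
Reactants: 41 5-(benzyloxy)-1′,8-dibromo-4,4′-dimethoxy-2,2′-dimethyl-6,6′-binaphthalen-5′-ol
Product: 42 5,5′-bis(benzyloxy)-1′,8-dibromo-4,4′-dimethoxy-2,2′-dimethyl-6,6′-binaphthalene
Conditions: BnBr, Cs2CO3, DMF, rt → 50 °C
Reagents that add atoms: benzyl bromide, BrCc1ccccc1
Why: Williamson benzylation of the hindered naphthol through its caesium phenoxide masks the acidic, electron-releasing hydroxyl before the cross-coupling.

Step 28
Reactants: 42 5,5′-bis(benzyloxy)-1′,8-dibromo-4,4′-dimethoxy-2,2′-dimethyl-6,6′-binaphthalene; 36 (1R,3R)-2-benzyl-8-(benzyloxy)-1,3-dimethyl-5-(4,4,5,5-tetramethyl-1,3,2-dioxaborolan-2-yl)-1,2,3,4-tetrahydroisoquinoline (2.6 equiv)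
Product: 43 5,5′-bis(benzyloxy)-4,4′-dimethoxy-2,2′-dimethyl-6,6′-binaphthalene bearing a (1R,3R)-2-benzyl-8-(benzyloxy)-1,3-dimethyl-1,2,3,4-tetrahydroisoquinolin-5-yl group at C8 and at C1′
Conditions: Pd2(dba)3 (5 mol%), SPhos (20 mol%), K3PO4, toluene/H2O 10:1, 100 °C
Reagents that add atoms: none
Why: Double Suzuki–Miyaura coupling, in which the electron-rich bulky biarylphosphine supports oxidative addition at both hindered aryl bromides and transmetalation of the ortho-substituted boronate, forming both naphthalene–isoquinoline bonds without touching the stereocentres (a mixture of atropisomers about the two new axes is expected).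

Step 29
Reactants: 43 hexabenzyl-protected bis(isoquinolinyl)binaphthalene
Product: 44 CNP0077060.1, 4,4′-dimethoxy-2,2′-dimethyl-6,6′-binaphthalene-5,5′-diol bearing a (1R,3R)-8-hydroxy-1,3-dimethyl-1,2,3,4-tetrahydroisoquinolin-5-yl group at C8 and at C1′
Conditions: H2 (1 atm), 10% Pd/C, MeOH/EtOAc, AcOH (cat.), rt
Reagents that add atoms: none
Why: Catalytic hydrogenolysis cleaves the four O-benzyl ethers and the two exocyclic N-benzyl groups while the methyl ethers, the aromatic rings and the C1/C3 stereocentres are unaffected, giving the target.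

**Compound list**

1 | 2-bromo-5-hydroxybenzaldehyde | O=Cc1cc(O)ccc1Br | starting material
2 | 2-bromo-5-isopropoxybenzaldehyde | CC(C)Oc1ccc(Br)c(C=O)c1 | intermediate
3 | diethyl succinate | CCOC(=O)CCC(=O)OCC | starting material
4 | (E)-4-(2-bromo-5-isopropoxyphenyl)-3-(ethoxycarbonyl)but-3-enoic acid | CCOC(=O)/C(CC(=O)O)=C/c1cc(OC(C)C)ccc1Br | intermediate
5 | ethyl 8-bromo-4-hydroxy-5-isopropoxynaphthalene-2-carboxylate | CCOC(=O)c1cc(O)c2c(OC(C)C)ccc(Br)c2c1 | intermediate (not isolated)
6 | ethyl 4-acetoxy-8-bromo-5-isopropoxynaphthalene-2-carboxylate | CCOC(=O)c1cc(OC(C)=O)c2c(OC(C)C)ccc(Br)c2c1 | intermediate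
7 | potassium 5-bromo-3-(ethoxycarbonyl)-8-isopropoxynaphthalen-1-olate | CCOC(=O)c1cc([O-])c2c(OC(C)C)ccc(Br)c2c1.[K+] | intermediate (not isolated)
8 | ethyl 8-bromo-5-isopropoxy-4-methoxynaphthalene-2-carboxylate | CCOC(=O)c1cc(OC)c2c(OC(C)C)ccc(Br)c2c1 | intermediate
9 | (8-bromo-5-isopropoxy-4-methoxynaphthalen-2-yl)methanol | OCc1cc(OC)c2c(OC(C)C)ccc(Br)c2c1 | intermediate
10 | (8-bromo-5-isopropoxy-4-methoxynaphthalen-2-yl)methyl methanesulfonate | CS(=O)(=O)OCc1cc(OC)c2c(OC(C)C)ccc(Br)c2c1 | intermediate (not isolated)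
11 | 1-bromo-4-isopropoxy-5-methoxy-7-methylnaphthalene | Cc1cc(OC)c2c(OC(C)C)ccc(Br)c2c1 | intermediate
12 | 4-bromo-8-methoxy-6-methylnaphthalen-1-ol | Cc1cc(OC)c2c(O)ccc(Br)c2c1 | intermediate
13 | 4-bromo-1-hydroxy-8-methoxy-6-methylnaphthalene-2-carbaldehyde | Cc1cc(OC)c2c(O)c(C=O)cc(Br)c2c1 | intermediate
14 | 1-(benzyloxy)-4-bromo-8-methoxy-6-methylnaphthalene-2-carbaldehyde | Cc1cc(OC)c2c(OCc3ccccc3)c(C=O)cc(Br)c2c1 | intermediate
15 | 1-[1-(benzyloxy)-4-bromo-8-methoxy-6-methylnaphthalen-2-yl]prop-2-en-1-ol (racemic) | C=CC(O)c1cc(Br)c2cc(C)cc(OC)c2c1OCc1ccccc1 | intermediate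
16 | 1-(benzyloxy)-4-bromo-2-[(E)-3-bromoprop-1-en-1-yl]-8-methoxy-6-methylnaphthalene | BrC/C=C/c1cc(Br)c2cc(C)cc(OC)c2c1OCc1ccccc1 | intermediate
17 | 3,5-dimethoxytoluene | COc1cc(C)cc(OC)c1 | starting material
18 | (2,6-dimethoxy-4-methylphenyl)lithium | [Li]c1c(OC)cc(C)cc1OC | intermediate (not isolated)
19 | 2,6-dimethoxy-4-methylbenzaldehyde | COc1cc(C)cc(OC)c1C=O | intermediate
20 | 3-bromo-2,6-dimethoxy-4-methylbenzaldehyde | COc1cc(C)c(Br)c(OC)c1C=O | intermediate
21 | 3-bromo-2-hydroxy-6-methoxy-4-methylbenzaldehyde | COc1cc(C)c(Br)c(O)c1C=O | intermediate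
22 | 6-bromo-2-formyl-3-methoxy-5-methylphenyl trifluoromethanesulfonate | COc1cc(C)c(Br)c(OS(=O)(=O)C(F)(F)F)c1C=O | intermediate
23 | 3-bromo-6-methoxy-4-methyl-2-vinylbenzaldehyde | COc1cc(C)c(Br)c(C=C)c1C=O | intermediate
24 | 1-(benzyloxy)-3-bromobenzene | Brc1cccc(OCc2ccccc2)c1 | starting material
25 | tert-butyl (R)-4-methyl-1,2,3-oxathiazolidine-3-carboxylate 2,2-dioxide | C[C@@H]1COS(=O)(=O)N1C(=O)OC(C)(C)C | starting material
26 | [3-(benzyloxy)phenyl]magnesium bromide | Br[Mg]c1cccc(OCc2ccccc2)c1 | intermediate (not isolated)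
27 | (R)-N-{1-[3-(benzyloxy)phenyl]propan-2-yl}-N-(tert-butoxycarbonyl)sulfamic acid (formed as its magnesium salt) | C[C@H](Cc1cccc(OCc2ccccc2)c1)N(C(=O)OC(C)(C)C)S(=O)(=O)O | intermediate (not isolated)
28 | tert-butyl (R)-{1-[3-(benzyloxy)phenyl]propan-2-yl}carbamate | C[C@H](Cc1cccc(OCc2ccccc2)c1)NC(=O)OC(C)(C)C | intermediate
29 | tert-butyl (R)-{1-[5-(benzyloxy)-2-bromophenyl]propan-2-yl}carbamate | C[C@H](Cc1cc(OCc2ccccc2)ccc1Br)NC(=O)OC(C)(C)C | intermediate
30 | (R)-1-[5-(benzyloxy)-2-bromophenyl]propan-2-amine (formed as its trifluoroacetate) | C[C@H](Cc1cc(OCc2ccccc2)ccc1Br)N | intermediate (not isolated)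
31 | (R)-N-{1-[5-(benzyloxy)-2-bromophenyl]propan-2-yl}acetamide | C[C@H](Cc1cc(OCc2ccccc2)ccc1Br)NC(C)=O | intermediate
32 | (R)-8-(benzyloxy)-5-bromo-1,3-dimethyl-3,4-dihydroisoquinoline | CC1=N[C@H](C)Cc2c(Br)ccc(OCc3ccccc3)c12 | intermediate
33 | (1R,3R)-8-(benzyloxy)-5-bromo-1,3-dimethyl-1,2,3,4-tetrahydroisoquinoline | C[C@@H]1Cc2c(Br)ccc(OCc3ccccc3)c2[C@@H](C)N1 | intermediate
34 | (1R,3R)-2-benzyl-8-(benzyloxy)-5-bromo-1,3-dimethyl-1,2,3,4-tetrahydroisoquinoline | C[C@@H]1Cc2c(Br)ccc(OCc3ccccc3)c2[C@@H](C)N1Cc1ccccc1 | intermediate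
35 | [(1R,3R)-2-benzyl-8-(benzyloxy)-1,3-dimethyl-1,2,3,4-tetrahydroisoquinolin-5-yl]lithium | [Li]c1ccc(OCc2ccccc2)c2c1C[C@@H](C)N(Cc1ccccc1)[C@@H]2C | intermediate (not isolated)
36 | (1R,3R)-2-benzyl-8-(benzyloxy)-1,3-dimethyl-5-(4,4,5,5-tetramethyl-1,3,2-dioxaborolan-2-yl)-1,2,3,4-tetrahydroisoquinoline | CC1(C)OB(OC1(C)C)c1ccc(OCc2ccccc2)c2c1C[C@@H](C)N(Cc1ccccc1)[C@@H]2C | intermediate
37 | {(E)-3-[1-(benzyloxy)-4-bromo-8-methoxy-6-methylnaphthalen-2-yl]allyl}indium dibromide (drawn as the monomer) | Br[In](Br)C/C=C/c1cc(Br)c2cc(C)cc(OC)c2c1OCc1ccccc1 | intermediate (not isolated)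
38 | 1-(3-bromo-6-methoxy-4-methyl-2-vinylphenyl)-2-[5-(benzyloxy)-8-bromo-4-methoxy-2-methylnaphthalen-6-yl]but-3-en-1-ol (racemic, mainly anti) | C=CC(C(O)c1c(OC)cc(C)c(Br)c1C=C)c1cc(Br)c2cc(C)cc(OC)c2c1OCc1ccccc1 | intermediate
39 | 1-(3-bromo-6-methoxy-4-methyl-2-vinylphenyl)-2-[5-(benzyloxy)-8-bromo-4-methoxy-2-methylnaphthalen-6-yl]but-3-en-1-one (racemic) | C=CC(C(=O)c1c(OC)cc(C)c(Br)c1C=C)c1cc(Br)c2cc(C)cc(OC)c2c1OCc1ccccc1 | intermediate
40 | 2-[5-(benzyloxy)-8-bromo-4-methoxy-2-methylnaphthalen-6-yl]-5-bromo-8-methoxy-6-methylnaphthalen-1(2H)-one | O=C1C(c2cc(Br)c3cc(C)cc(OC)c3c2OCc2ccccc2)C=Cc2c(Br)c(C)cc(OC)c12 | intermediate (not isolated)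
41 | 5-(benzyloxy)-1′,8-dibromo-4,4′-dimethoxy-2,2′-dimethyl-6,6′-binaphthalen-5′-ol | Oc1c(-c2cc(Br)c3cc(C)cc(OC)c3c2OCc2ccccc2)ccc2c(Br)c(C)cc(OC)c12 | intermediate
42 | 5,5′-bis(benzyloxy)-1′,8-dibromo-4,4′-dimethoxy-2,2′-dimethyl-6,6′-binaphthalene | Cc1cc(OC)c2c(OCc3ccccc3)c(-c3cc(Br)c4cc(C)cc(OC)c4c3OCc3ccccc3)ccc2c1Br | intermediate
43 | hexabenzyl-protected target (N-benzyl and O-benzyl on each (1R,3R)-isoquinoline; benzyl ethers at C5 and C5′) | Cc1cc(OC)c2c(OCc3ccccc3)c(-c3cc(-c4ccc(OCc5ccccc5)c5c4C[C@@H](C)N(Cc4ccccc4)[C@@H]5C)c4cc(C)cc(OC)c4c3OCc3ccccc3)ccc2c1-c1ccc(OCc2ccccc2)c2c1C[C@@H](C)N(Cc1ccccc1)[C@@H]2C | intermediate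
44 | CNP0077060.1 | COc1cc(C)cc2c(-c3ccc(O)c4c3C[C@@H](C)N[C@@H]4C)cc(-c3ccc4c(-c5ccc(O)c6c5C[C@@H](C)N[C@@H]6C)c(C)cc(OC)c4c3O)c(O)c12 | target

**Step count and risks**

Total steps: 29. Longest linear sequence: 17 steps (steps 1–11, then 24–29, from 2-bromo-5-hydroxybenzaldehyde).

Most likely to fail:

1. Step 26 (key ring closure). The β,γ-double bond of ketone 39 may migrate into conjugation with the carbonyl, through enolisation of the doubly activated α-hydrogen or through ruthenium hydride species, faster than the ring closes; this would remove the terminal alkene that metathesis needs. Fallback: set out from alcohol 38 and run the ring-closing metathesis with the same catalyst at the alcohol oxidation level, where the α-hydrogen is not acidic, to give 2-[5-(benzyloxy)-8-bromo-4-methoxy-2-methylnaphthalen-6-yl]-5-bromo-8-methoxy-6-methyl-1,2-dihydronaphthalen-1-ol F1. Buffered Dess–Martin oxidation of this allylic, benzylic alcohol gives naphthalenone 40, which enolises, and the route is rejoined at 41.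

2. Step 28 (double cross-coupling). Oxidative addition and transmetalation at the C1′ bromide of naphthalene B, flanked by the C2′ methyl group and the peri hydrogen, may be so slow that coupling stalls after the C8 position of naphthalene A while the boronate is consumed by protodeboronation. Fallback: set out from bromide 34; bromine–lithium exchange (n-BuLi, THF, −78 °C) and transmetalation with ZnCl2 give [(1R,3R)-2-benzyl-8-(benzyloxy)-1,3-dimethyl-1,2,3,4-tetrahydroisoquinolin-5-yl]zinc chloride F2. A Negishi coupling of F2 (3 equiv) with dibromide 42 using PdCl2(IPr)(3-chloropyridine) in THF/NMP at 60 °C needs no base and cannot lose the nucleophile by protodeboronation; it rejoins the route at 43.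

3. Step 24 (fragment union). The electron-rich allylic bromide 16 may ionise, hydrolyse or homocouple faster than its indium reagent adds to the doubly ortho-substituted aldehyde, or reversible addition may drain material to the linear α-adduct. Fallback: set out from allylic alcohol 15; methyl chloroformate and pyridine give the branched carbonate 1-[1-(benzyloxy)-4-bromo-8-methoxy-6-methylnaphthalen-2-yl]allyl methyl carbonate F3. Copper-catalysed γ-selective borylation with B2pin2 (CuCl, Xantphos, KOtBu, THF, 0 °C) gives the stable (E)-allyl pinacol boronate 2-{(E)-3-[1-(benzyloxy)-4-bromo-8-methoxy-6-methylnaphthalen-2-yl]allyl}-4,4,5,5-tetramethyl-1,3,2-dioxaborolane F4. Thermal allylboration of aldehyde 23 (toluene, 80 °C) through a closed chair transition state is γ-selective and irreversible, and the route is rejoined at alcohol 38.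

Further compounds

F1 | step 26 | 2-[5-(benzyloxy)-8-bromo-4-methoxy-2-methylnaphthalen-6-yl]-5-bromo-8-methoxy-6-methyl-1,2-dihydronaphthalen-1-ol | OC1C(c2cc(Br)c3cc(C)cc(OC)c3c2OCc2ccccc2)C=Cc2c(Br)c(C)cc(OC)c12
F2 | step 28 | [(1R,3R)-2-benzyl-8-(benzyloxy)-1,3-dimethyl-1,2,3,4-tetrahydroisoquinolin-5-yl]zinc chloride | Cl[Zn]c1ccc(OCc2ccccc2)c2c1C[C@@H](C)N(Cc1ccccc1)[C@@H]2C
F3 | step 24 | 1-[1-(benzyloxy)-4-bromo-8-methoxy-6-methylnaphthalen-2-yl]allyl methyl carbonate | COC(=O)OC(C=C)c1cc(Br)c2cc(C)cc(OC)c2c1OCc1ccccc1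
F4 | step 24 | 2-{(E)-3-[1-(benzyloxy)-4-bromo-8-methoxy-6-methylnaphthalen-2-yl]allyl}-4,4,5,5-tetramethyl-1,3,2-dioxaborolane | CC1(C)OB(C/C=C/c2cc(Br)c3cc(C)cc(OC)c3c2OCc2ccccc2)OC1(C)C
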